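**Retrosynthetic overview**
1. The target (2S,3S) is the global debenzylation product of a pentabenzyl-protected (E)-stilbene. That stilbene comes from a Heck coupling of an aryl bromide with 4-benzyloxy-3-methoxystyrene.
2. The trans-2,3-diaryl-dihydrobenzofuran comes from acid-mediated C2 epimerization of the cis isomer. The cis isomer is the product of the key step: an enantioselective Rh(II) donor/donor-carbene C–H insertion into one of two homotopic benzylic O–CH2Ar groups of a symmetrical 2,6-bis(benzyloxy)diaryl diazomethane. This forms the only ring in the synthesis, sets C3, and sets C2 as cis. The unreacted O–CH2Ar group becomes the C4–OH.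
3. The diazo compound comes from the hydrazone of a diaryl ketone. The ketone is built by adding 3,5-bis(benzyloxy)phenyllithium to 4-bromo-2,6-bis(benzyloxy)benzaldehyde, then oxidizing. The aldehyde comes from double SNAr on 4-bromo-2,6-difluorobenzaldehyde.

Assumptions:
- Rh2(S-PTTL)4 is assumed to give the (3S) series (the R-catalyst gives the enantiomer).
- Donor/donor insertion is assumed to be cis-selective, so a separate epimerization step is included.

---

**Step 1**
Reactants: 1 (2-methoxy-4-vinylphenol); 2 (benzyl bromide)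
Product: 3 (1-benzyloxy-2-methoxy-4-vinylbenzene)
Conditions: BnBr, K2CO3, DMF, rt, 12 h (BHT trace)
Reagents that add atoms: benzyl bromide, BrCc1ccccc1 (compound 2)
Why: Williamson O-benzylation of the phenol gives the Heck partner; the vinyl group is untouched.

**Step 2**
Reactants: 4 (4-bromo-2,6-difluorobenzaldehyde); 5 ([4-(benzyloxy)-3-methoxyphenyl]methanol)
Product: 6 (4-bromo-2,6-bis{[4-(benzyloxy)-3-methoxybenzyl]oxy}benzaldehyde)
Conditions: 5 (2.4 equiv), NaH (2.6 equiv), DMF, 0 °C → rt, 6 h
Reagents that add atoms: none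
Why: The ortho-fluorines are activated by the formyl group (double SNAr); the Br and aldehyde survive, and the product is a symmetrical bis-ether with no stereocenter.

**Step 3**
Reactants: 7 (1-bromo-3,5-bis(benzyloxy)benzene); 6
Product: 8 (diarylmethanol: [3,5-bis(benzyloxy)phenyl][4-bromo-2,6-bis(ArCH2O)phenyl]methanol, Ar = 4-BnO-3-MeO-C6H3)
Conditions: 7 + n-BuLi, THF, −78 °C, 30 min; then add 6, −78 → 0 °C
Reagents that add atoms: none
Why: Li–Br exchange gives the aryllithium, which adds to the aldehyde faster than it exchanges with the hindered aryl bromide (1,2-addition, no stereocenter to control).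

**Step 4**
Reactants: 8
Product: 9 (diaryl ketone)
Conditions: Dess–Martin periodinane, NaHCO3, CH2Cl2, rt, 1 h
Reagents that add atoms: none
Why: Mild oxidation of the benzhydrol leaves the benzyl ethers and the aryl bromide intact.

**Step 5**
Reactants: 9; 10 (hydrazine hydrate)
Product: 11 (diaryl ketone hydrazone)
Conditions: N2H4·H2O (30 equiv), AcOH cat., n-BuOH, 110 °C, sealed tube, 48 h
Reagents that add atoms: hydrazine, NN (compound 10)
Why: Condensation to the N–H hydrazone; a large excess of hydrazine and heat overcome the 2,6-dialkoxy hindrance and suppress azine formation.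

**Step 6**
Reactants: 11
Product: 12 (diaryldiazomethane)
Conditions: activated MnO2 (15 equiv), CH2Cl2, 0 °C → rt, 1 h, dark; filter; use crude
Reagents that add atoms: none
Why: MnO2 dehydrogenates N–H hydrazones to diaryldiazoalkanes, and the other groups are inert to it.

**Step 7**
Reactants: 12
Product: 13 ((2R,3S)-cis-6-bromo-4-[(4-BnO-3-MeO-benzyl)oxy]-2-(4-BnO-3-MeO-phenyl)-3-[3,5-bis(BnO)phenyl]-2,3-dihydrobenzofuran)
Conditions: Rh2(S-PTTL)4 (2 mol%), CH2Cl2, 23 °C, slow addition of diazo solution over 1 h, 3 h; N2 lost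
Reagents that add atoms: none
Why: Proposed new method: the Rh-bound electron-rich diarylcarbene abstracts hydride from the hydridic p-alkoxybenzylic O–CH2 and collapses through a five-membered transition state, so the chiral tetracarboxylate selects the carbene face and pro-H and sets C3 (S) with cis C2 (R), and both ortho ethers give the same enantiomer by symmetry. The closest known reaction is Rh2(S-PTTL)4-catalysed donor/donor carbene benzylic C–H insertion to cis-2,3-disubstituted dihydrobenzofurans.

**Step 8**
Reactants: 13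
Product: 14 ((2S,3S)-trans isomer)
Conditions: BF3·OEt2 (10 mol%), CH2Cl2, −20 °C, 2 h; Et3N quench
Reagents that add atoms: none
Why: Proposed new method: Lewis-acid ionization of the C2–O bond gives a p-alkoxybenzylic cation and aryloxy–BF3 species, and re-closure anti to the C3 aryl gives the thermodynamic trans isomer; C3 is never ionized, so its configuration is retained. The closest known reaction is acid-mediated cis→trans equilibration of 2-aryl-dihydrobenzofurans and flavan-type benzylic aryl ethers.

**Step 9**
Reactants: 14; 3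
Product: 15 (pentabenzyl-protected (E)-stilbene, (2S,3S))
Conditions: Pd(OAc)2 (5 mol%), P(o-tol)3 (10 mol%), Et3N (3 equiv), DMF, 100 °C, 16 h
Reagents that add atoms: none
Why: Mizoroki–Heck coupling of the aryl bromide with the styrene gives the trans-stilbene selectively, and the C2 and C3 stereocenters are not involved.

**Step 10**
Reactants: 15
Product: 16 (Bisisorhapontigenin B)
Conditions: BCl3 (1 M in CH2Cl2, 20 equiv), pentamethylbenzene (15 equiv), CH2Cl2, −78 °C, 2 h; then MeOH, aq. NaHCO3
Reagents that add atoms: none (the new OH hydrogens come from work-up)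
Why: BCl3/pentamethylbenzene cleaves the four aryl benzyl ethers and the C4 O-(4-BnO-3-MeO-benzyl) ether to free phenols, the cation scavenger traps benzyl cations, and the two aryl methyl ethers and the stilbene survive at −78 °C; the stereocenters are unchanged.

---

**Compound list**

| No. | Name | SMILES | Role |
|---|---|---|---|
| 1 | 2-Methoxy-4-vinylphenol | C=Cc1ccc(O)c(OC)c1 | starting material |
| 2 | Benzyl bromide | BrCc1ccccc1 | starting material (reagent) |
| 3 | 1-Benzyloxy-2-methoxy-4-vinylbenzene | C=Cc1ccc(OCc2ccccc2)c(OC)c1 | intermediate |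
| 4 | 4-Bromo-2,6-difluorobenzaldehyde | O=Cc1c(F)cc(Br)cc1F | starting material |
| 5 | [4-(Benzyloxy)-3-methoxyphenyl]methanol | OCc1ccc(OCc2ccccc2)c(OC)c1 | starting material |
| 6 | 4-Bromo-2,6-bis{[4-(benzyloxy)-3-methoxybenzyl]oxy}benzaldehyde | O=Cc1c(OCc2ccc(OCc3ccccc3)c(OC)c2)cc(Br)cc1OCc1ccc(OCc2ccccc2)c(OC)c1 | intermediate |
| 7 | 1-Bromo-3,5-bis(benzyloxy)benzene | Brc1cc(OCc2ccccc2)cc(OCc2ccccc2)c1 | starting material |
| 8 | Diarylmethanol | OC(c1cc(OCc2ccccc2)cc(OCc2ccccc2)c1)c1c(OCc2ccc(OCc3ccccc3)c(OC)c2)cc(Br)cc1OCc1ccc(OCc2ccccc2)c(OC)c1 | intermediate |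
| 9 | Diaryl ketone | O=C(c1cc(OCc2ccccc2)cc(OCc2ccccc2)c1)c1c(OCc2ccc(OCc3ccccc3)c(OC)c2)cc(Br)cc1OCc1ccc(OCc2ccccc2)c(OC)c1 | intermediate |
| 10 | Hydrazine (hydrate) | NN | starting material (reagent) |
| 11 | Ketone hydrazone | NN=C(c1cc(OCc2ccccc2)cc(OCc2ccccc2)c1)c1c(OCc2ccc(OCc3ccccc3)c(OC)c2)cc(Br)cc1OCc1ccc(OCc2ccccc2)c(OC)c1 | intermediate |
| 12 | Diaryldiazomethane | [N-]=[N+]=C(c1cc(OCc2ccccc2)cc(OCc2ccccc2)c1)c1c(OCc2ccc(OCc3ccccc3)c(OC)c2)cc(Br)cc1OCc1ccc(OCc2ccccc2)c(OC)c1 | intermediate |
| 13 | (2R,3S)-cis-dihydrobenzofuran (Br, protected) | Brc1cc(OCc2ccc(OCc3ccccc3)c(OC)c2)c4c(c1)O[C@@H](c5ccc(OCc6ccccc6)c(OC)c5)[C@H]4c7cc(OCc8ccccc8)cc(OCc9ccccc9)c7 | intermediate |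
| 14 | (2S,3S)-trans-dihydrobenzofuran (Br, protected) | Brc1cc(OCc2ccc(OCc3ccccc3)c(OC)c2)c4c(c1)O[C@H](c5ccc(OCc6ccccc6)c(OC)c5)[C@H]4c7cc(OCc8ccccc8)cc(OCc9ccccc9)c7 | intermediate |
| 15 | Pentabenzyl (E)-stilbene | COc1cc(/C=C/c2cc(OCc3ccc(OCc4ccccc4)c(OC)c3)c5c(c2)O[C@H](c6ccc(OCc7ccccc7)c(OC)c6)[C@H]5c8cc(OCc9ccccc9)cc(OCc%10ccccc%10)c8)ccc1OCc1ccccc1 | intermediate |
| 16 | Bisisorhapontigenin B | COc1cc(/C=C/c2cc(O)c3c(c2)O[C@H](c2ccc(O)c(OC)c2)[C@H]3c2cc(O)cc(O)c2)ccc1O | target |

---

**Totals**
- Total steps: 10, including the one-step preparation of the Heck partner (Step 1).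
- Longest linear sequence: 9 steps (Steps 2–10, from 4-bromo-2,6-difluorobenzaldehyde).

**Three steps most likely to fail**
1. **Step 7 (Rh insertion).** The carbene is very hindered and electron-rich, and the ee, the cis/trans ratio, and competing azine formation are all uncertain.
   - Fallback: run the insertion racemic with an achiral catalyst (Rh2(esp)2), then epimerize, carry through Heck and deprotection, and resolve compound 16 (or 15) by preparative chiral-phase HPLC.
2. **Step 5 (hydrazone of a 2,6-dialkoxybenzophenone).** Condensation may stall.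
   - Fallback: skip the ketone. Do the SNAr on 4-bromo-2,6-difluorobenzonitrile, add aryllithium 7 by inverse addition to give the N-lithio ketimine, and quench with hydrazine to form hydrazone 11 directly.
3. **Step 10 (global BCl3 debenzylation).** The acid-labile dihydrobenzofuran and the stilbene may be damaged.
   - Fallback: reorder. Debenzylate the aryl bromide 14 with BCl3 first (no stilbene present), then install the (E)-stilbene on the unprotected bromide by aqueous Suzuki coupling with (E)-2-(4-hydroxy-3-methoxyphenyl)vinyl-Bpin.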